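The cyclohexenone ring (C1 tertiary carbinol, C2 ketone, C3=C4, C5 carbinol, C6 benzoyloxy carbon; C7 exocyclic CH2) hides two symmetric, achiral pieces: C7–C1–C6 is dihydroxyacetone dibenzoate and C2–C5 is (Z)-butenedial. C5(OH)–C6 next to a C1 ketone is an aldol retron; the tertiary α-ketol C1(OH)–C2(=O) is a crossed-benzoin retron. In one flask, a chiral acyloxyborane-catalysed syn-Mukaiyama aldol forms C5–C6 (setting C5 and C6), then a triazolylidene-catalysed 6-exo benzoin of the remaining formyl group onto the C1 ketone forms C1–C2 (setting C1). The precursors are the enol silane of the diester ketone and the dialdehyde made from furan.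

Key step: step 4

Remark: the tartaric acid enantiomer of the borane catalyst is assigned from the usual facial model of this catalyst class (attack on the aldehyde face that gives 5R); the antipodal ligand is taken should the sense prove opposite.

Step 1
Reactants: 1 1,3-dihydroxyacetone (commercial crystalline dimer, reacting as the monomer)
Product: 2 2-oxopropane-1,3-diyl dibenzoate
Conditions: BzCl (2.2 equiv), pyridine, CH2Cl2, 0 °C to rt
Reagents that add atoms: benzoyl chloride, O=C(Cl)c1ccccc1
Why: Base-mediated O-acylation (esterification with an acid chloride) of both primary hydroxyl groups, the dimer opening to the monomeric ketone in pyridine; no stereocenter is involved.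

Step 2
Reactants: 2 2-oxopropane-1,3-diyl dibenzoate
Product: 3 (Z)-2-(trimethylsilyloxy)prop-1-ene-1,3-diyl dibenzoate
Conditions: Me3SiOSO2CF3 (1.1 equiv), Et3N (1.3 equiv), CH2Cl2, 0 °C; pentane extraction without aqueous work-up
Reagents that add atoms: trimethylsilyl trifluoromethanesulfonate, C[Si](C)(C)OS(=O)(=O)C(F)(F)F
Why: Soft enolisation with silyl triflate and amine (silyl enol ether formation) on a ketone whose two α-carbons are equivalent, so only one regioisomer can form; the Z isomer is expected and the geometry does not matter for the next step.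

Step 3
Reactants: 4 furan
Product: 5 (Z)-but-2-enedial
Conditions: dimethyldioxirane (1.0 equiv), acetone, −20 °C to 0 °C; solvent exchanged for EtCN at or below 0 °C, solution used at once
Reagents that add atoms: dimethyldioxirane, CC1(C)OO1
Why: Oxidative ring opening of furan, in which dioxirane epoxidation of one ring double bond is followed by collapse of the 2,3-epoxide to the cis-enedial, the Z geometry being inherited from the ring.

Step 4
Reactants: 3 (Z)-2-(trimethylsilyloxy)prop-1-ene-1,3-diyl dibenzoate; 5 (Z)-but-2-enedial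
Product: 8 [(1R,5R,6S)-6-(benzoyloxy)-1,5-dihydroxy-2-oxocyclohex-3-en-1-yl]methyl benzoate, via silyl aldol 6 (not isolated), via ring-closed silyl ether 7 (not isolated)
Conditions: acyloxyborane from (2S,3S)-2-O-(2,6-diisopropoxybenzoyl)tartaric acid and BH3·THF (1:1, 10 mol%), EtCN, −78 °C; then in the same flask iPr2NEt (40 mol%), 2-(pentafluorophenyl)-6,7-dihydro-5H-pyrrolo[2,1-c][1,2,4]triazol-2-ium tetrafluoroborate (20 mol%), CH2Cl2, −78 °C to rt; then citric acid (cat.), MeOH, 0 °C
Reagents that add atoms: none
Why: The boron Lewis acid activates one of the two equivalent formyl groups of 5 and the enol silane adds through an open transition state with silyl transfer (catalytic asymmetric Mukaiyama aldol) to give 6; the amine then releases the triazolylidene, which adds to the remaining formyl group, the resulting acyl-anion equivalent attacks the C1 ketone (intramolecular crossed aldehyde–ketone benzoin) to give 7, and mild acid removes the silyl group. The closest known reaction types are the acyloxyborane-catalysed syn-selective aldol of ketone enol silanes with enals and the carbene-catalysed cyclisation of keto aldehydes to six-membered tertiary α-ketols. The ring closes in a 6-exo-trig mode, C2 attacking the carbonyl carbon C1 whose oxygen stays outside the ring, and the Z alkene holds the two ends within reach. C5 (R) is set by the catalyst, which exposes one face of the complexed aldehyde, and C6 (S) follows from the syn preference of the open transition state, which does not depend on enol silane geometry. C1 (R) is set by the substrate: in the chair-like closure the C5 silyloxy and C6 benzoyloxy groups sit pseudo-equatorial and the ketone oxygen points toward the hydroxyl of the carbene adduct, so the new C1–O bond is equatorial and the benzoyloxymethyl group axial. The step needs mono-addition to the dialdehyde, secured by 1:1 stoichiometry and the lower electrophilicity of the γ-silyloxy enal 6, and bond formation at the acyl carbon in place of β-protonation, secured by the aprotic medium, the N-pentafluorophenyl carbene and the fact that attack through the β-carbon would need a four-membered ring.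

Compound list
1 | 1,3-dihydroxyacetone (commercial crystalline dimer; monomer drawn) | OCC(=O)CO | starting material
2 | 2-oxopropane-1,3-diyl dibenzoate | O=C(COC(=O)c1ccccc1)COC(=O)c1ccccc1 | intermediate
3 | (Z)-2-(trimethylsilyloxy)prop-1-ene-1,3-diyl dibenzoate | O=C(O/C=C(/COC(=O)c1ccccc1)O[Si](C)(C)C)c1ccccc1 | intermediate
4 | furan | c1ccoc1 | starting material
5 | (Z)-but-2-enedial | O=C/C=C\C=O | intermediate
6 | (2Z,4R,5S)-5,7-bis(benzoyloxy)-6-oxo-4-(trimethylsilyloxy)hept-2-enal | O=C(c1ccccc1)OCC(=O)[C@@H](OC(=O)c1ccccc1)[C@H](O[Si](C)(C)C)/C=C\C=O | intermediate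
7 | [(1R,5R,6S)-6-(benzoyloxy)-1-hydroxy-2-oxo-5-(trimethylsilyloxy)cyclohex-3-en-1-yl]methyl benzoate | O=C(OC[C@]1(O)C(=O)C=C[C@@H](O[Si](C)(C)C)[C@@H]1OC(=O)c1ccccc1)c1ccccc1 | intermediate
8 | [(1R,5R,6S)-6-(benzoyloxy)-1,5-dihydroxy-2-oxocyclohex-3-en-1-yl]methyl benzoate | O=C(OC[C@]1(O)C(=O)C=C[C@@H](O)[C@@H]1OC(=O)c1ccccc1)c1ccccc1 | target

Total step count: 4. Longest linear sequence: 3 steps (steps 1, 2 and 4).

Steps most likely to fail

Step 4. Two-point binding of the cis-dialdehyde to boron may erode face selectivity, the Z-enal may isomerise before ring closure, the carbene may be lost to the boron Lewis acid, and the enal-derived acyl-anion equivalent may be protonated at the β-carbon or add conjugately to a second molecule instead of closing the ring. Fallback, from 3 and back at 8: the unsaturated dialdehyde is replaced by butanedial F1 and the alkene is introduced last. The same borane-catalysed aldol of 3 with F1 should give the saturated silyl aldol (4R,5S)-5,7-bis(benzoyloxy)-6-oxo-4-(trimethylsilyloxy)heptanal F2, which is isolated and cyclised with the same triazolium salt and iPr2NEt (benzoin of a plain aliphatic aldehyde) to [(1R,2S,3R)-2-(benzoyloxy)-1-hydroxy-6-oxo-3-(trimethylsilyloxy)cyclohexyl]methyl benzoate F3. Me3SiOSO2CF3/Et3N converts it into the tris-silyl enol ether [(1R,5R,6S)-6-(benzoyloxy)-1,2,5-tris(trimethylsilyloxy)cyclohex-2-en-1-yl]methyl benzoate F4, enolisation being possible only toward C3 because C1 is quaternary. Pd(OAc)2 in MeCN (Saegusa–Ito oxidation) should then give the enone [(1R,5R,6S)-6-(benzoyloxy)-2-oxo-1,5-bis(trimethylsilyloxy)cyclohex-3-en-1-yl]methyl benzoate F5, and citric acid in MeOH frees 8.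

Step 3. Over-oxidation, Z-to-E isomerisation and oligomerisation of the dialdehyde during concentration and solvent exchange. Fallback, from 4 and back at 5: singlet-oxygen [4+2] cycloaddition to furan (O2, hν, tetraphenylporphyrin, CH2Cl2, −78 °C) gives the endoperoxide 2,3,7-trioxabicyclo[2.2.1]hept-5-ene F6, which PPh3 (1.0 equiv, −78 °C) reduces in the same cold solution to 5, so the dialdehyde is never concentrated.

Step 2. A 1,2-benzoyl shift through the enol derivative, formation of isomer mixtures, or loss of the silyl group on isolation. Fallback, from 2 and back at 8: the ketone itself serves as donor through an enamine, and the acceptor is a mono-protected alkynal that tolerates a primary amine. O-tert-Butyl-D-threonine (20 mol%, N-methylpyrrolidone/water, 4 °C; the L-catalyst if the sense proves opposite) should join 2 and 4,4-diethoxybut-2-ynal F7 to the syn-aldol (3S,4R)-7,7-diethoxy-4-hydroxy-2-oxohept-5-yne-1,3-diyl dibenzoate F8. Semi-hydrogenation (H2, Pd/CaCO3 poisoned with Pb(OAc)2, quinoline, EtOAc) gives (3S,4R,5Z)-7,7-diethoxy-4-hydroxy-2-oxohept-5-ene-1,3-diyl dibenzoate F9. Acetal hydrolysis (HCO2H/H2O, 0 °C) releases the (Z)-γ-hydroxy enal, which rests as the lactol (1S)-1-[(2R)-5-hydroxy-2,5-dihydrofuran-2-yl]-2-oxopropane-1,3-diyl dibenzoate F10, and the triazolium salt with iPr2NEt closes it by the crossed benzoin to 8.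

Further compounds
F1 | step 4 | butanedial | O=CCCC=O
F2 | step 4 | (4R,5S)-5,7-bis(benzoyloxy)-6-oxo-4-(trimethylsilyloxy)heptanal | O=C(c1ccccc1)OCC(=O)[C@@H](OC(=O)c1ccccc1)[C@H](O[Si](C)(C)C)CCC=O
F3 | step 4 | [(1R,2S,3R)-2-(benzoyloxy)-1-hydroxy-6-oxo-3-(trimethylsilyloxy)cyclohexyl]methyl benzoate | O=C(OC[C@]1(O)C(=O)CC[C@@H](O[Si](C)(C)C)[C@@H]1OC(=O)c1ccccc1)c1ccccc1
F4 | step 4 | [(1R,5R,6S)-6-(benzoyloxy)-1,2,5-tris(trimethylsilyloxy)cyclohex-2-en-1-yl]methyl benzoate | O=C(OC[C@]1(O[Si](C)(C)C)C(O[Si](C)(C)C)=CC[C@@H](O[Si](C)(C)C)[C@@H]1OC(=O)c1ccccc1)c1ccccc1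
F5 | step 4 | [(1R,5R,6S)-6-(benzoyloxy)-2-oxo-1,5-bis(trimethylsilyloxy)cyclohex-3-en-1-yl]methyl benzoate | O=C(OC[C@]1(O[Si](C)(C)C)C(=O)C=C[C@@H](O[Si](C)(C)C)[C@@H]1OC(=O)c1ccccc1)c1ccccc1
F6 | step 3 | 2,3,7-trioxabicyclo[2.2.1]hept-5-ene | C1=CC2OOC1O2
F7 | step 2 | 4,4-diethoxybut-2-ynal | CCOC(OCC)C#CC=O
F8 | step 2 | (3S,4R)-7,7-diethoxy-4-hydroxy-2-oxohept-5-yne-1,3-diyl dibenzoate | O=C(c1ccccc1)OCC(=O)[C@@H](OC(=O)c1ccccc1)[C@H](O)C#CC(OCC)OCC
F9 | step 2 | (3S,4R,5Z)-7,7-diethoxy-4-hydroxy-2-oxohept-5-ene-1,3-diyl dibenzoate | O=C(c1ccccc1)OCC(=O)[C@@H](OC(=O)c1ccccc1)[C@H](O)/C=C\C(OCC)OCC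
F10 | step 2 | (1S)-1-[(2R)-5-hydroxy-2,5-dihydrofuran-2-yl]-2-oxopropane-1,3-diyl dibenzoate | O=C(c1ccccc1)OCC(=O)[C@@H](OC(=O)c1ccccc1)[C@@H]1OC(O)C=C1
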